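The 6,8-linked biflavone is disconnected inside ring A of unit 1 (the flavone joined through C6) instead of at the biaryl bond. That ring is a phloroglucinol: carbons C5–C8, with oxygen on C5 and C7 and the unit 2 flavone (joined through its C8) on C6, come from an aryl-substituted 1-methoxy-1,3-bis(silyloxy)butadiene, and the ring-fusion bond C4a–C8a from the sulfone-activated C5=C6 bond of a 2-aryl-4-pyranone. One annulation makes C8–C8a and C4a–C5, closes ring A and, after loss of benzenesulfinic acid and methanol, leaves the free 5,7-diol with the biaryl bond already in place. Hydrogenolysis of two benzyl ethers then gives the target.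

Key step: step 7

Assumption: the target carries no axis descriptor, so the hindered C6–C8 biaryl axis is built without control (racemate if the rotamers are stable).

Structure check: diene 6, pyranone 11 and annulation product 13 agree atom for atom with the target (unit 1 bonded through C6, unit 2 through C8); no structure needed correction.

Design of the precursors:
- Pyranone 11 is assembled by acylating a preformed sulfonyl enaminone, so the one-carbon unit can only sit on the sulfonyl-bearing carbon.
- Diene 6 is made by one-pot soft double silylation, so no lithium amide meets the chromone.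
- The annulation is run in two stages (silyl triflate, then DBU), because the angular sulfone of the adduct has no acidified β-hydrogen and can leave only in an aromatising elimination.
- The double-bond geometries drawn for 6, 8 and 10 are of no consequence.

Step 1
Reactants: 1 acacetin
Product: 2 5,7-bis(benzyloxy)-2-(4-methoxyphenyl)-4H-chromen-4-one
Conditions: BnBr (2.6 equiv), K2CO3, DMF, 80 °C
Reagents that add atoms: benzyl bromide, BrCc1ccccc1
Why: Williamson ether synthesis, in which carbonate in warm DMF alkylates the acidic 7-hydroxyl at once and, with excess benzyl bromide, also the hydrogen-bonded 5-hydroxyl, while the methyl ether and the pyranone ring are inert.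

Step 2
Reactants: 2 5,7-bis(benzyloxy)-2-(4-methoxyphenyl)-4H-chromen-4-one
Product: 3 5,7-bis(benzyloxy)-8-iodo-2-(4-methoxyphenyl)-4H-chromen-4-one
Conditions: I2, AgOCOCF3, CH2Cl2, 0 → 20 °C, dark
Reagents that add atoms: iodine, II
Why: Electrophilic aromatic iodination should go to C8 of ring A, because with both oxygens alkylated there is no chelated 5-hydroxyl to direct to C6, C8 is para to the 5-ether and flanked by one ether only, and the anisyl ring is deactivated by the pyranone.

Step 3
Reactants: 3 5,7-bis(benzyloxy)-8-iodo-2-(4-methoxyphenyl)-4H-chromen-4-one; 4 methyl acetoacetate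
Product: 5 methyl 2-[5,7-bis(benzyloxy)-2-(4-methoxyphenyl)-4-oxo-4H-chromen-8-yl]-3-oxobutanoate
Conditions: CuI (20 mol %), L-proline (40 mol %), Cs2CO3, DMSO, 45 °C; aq. NH4Cl
Reagents that add atoms: none
Why: Hurtley-type (Ullmann-type) C-arylation, in which monovalent copper with an amino acid ligand couples an aryl iodide with the cesium enolate of a β-keto ester at a temperature low enough to keep the acetyl group, the new α-carbon being an enolisable centre that needs no control.

Step 4
Reactants: 5 methyl 2-[5,7-bis(benzyloxy)-2-(4-methoxyphenyl)-4-oxo-4H-chromen-8-yl]-3-oxobutanoate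
Product: 6 5,7-bis(benzyloxy)-8-[(1Z)-1-methoxy-1,3-bis(trimethylsilyloxy)buta-1,3-dien-2-yl]-2-(4-methoxyphenyl)-4H-chromen-4-one
Conditions: TMSOTf (2.6 equiv), Et3N (3.5 equiv), CH2Cl2–Et2O, 0 → 20 °C; ammonium salt removed, used crude
Reagents that add atoms: trimethylsilyl trifluoromethanesulfonate, C[Si](C)(C)OS(=O)(=O)C(F)(F)F
Why: Soft enolisation with a silyl triflate and a tertiary amine silylates both carbonyl oxygens of a 1,3-dicarbonyl compound in one operation to give the 1,3-bis(silyloxy)diene, without a lithium amide that could metalate or add to the chromone.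

Step 5
Reactants: 7 1-(phenylsulfonyl)propan-2-one
Product: 8 (3E)-4-(dimethylamino)-3-(phenylsulfonyl)but-3-en-2-one
Conditions: Me2NCH(OMe)2 (1.5 equiv), toluene, 60 °C
Reagents that add atoms: N,N-dimethylformamide dimethyl acetal, COC(OC)N(C)C
Why: Condensation of the only doubly activated methylene (between sulfone and ketone) with the formamide acetal gives the push–pull enaminone and so places the future C6 of the pyranone on the sulfonyl-bearing carbon before the aryl ketone is introduced.

Step 6
Reactants: 8 (3E)-4-(dimethylamino)-3-(phenylsulfonyl)but-3-en-2-one; 9 4-methoxybenzoyl chloride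
Product: 11 2-(4-methoxyphenyl)-5-(phenylsulfonyl)-4H-pyran-4-one, via acylated enaminone 10 (not isolated)
Conditions: LiN(SiMe3)2 (2.3 equiv), THF, −78 °C; 9, −78 → 0 °C; then CF3CO2H, 20 °C
Reagents that add atoms: none
Why: Crossed Claisen acylation of the lithium enolate of the methyl ketone (the only enolisable site), followed by acid-induced 6-endo addition–elimination of the new enol oxygen at the aminomethylene carbon with loss of dimethylamine, is the established enaminone route to 4-pyranones that carry an acceptor on C3.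

Step 7
Reactants: 6 5,7-bis(benzyloxy)-8-[(1Z)-1-methoxy-1,3-bis(trimethylsilyloxy)buta-1,3-dien-2-yl]-2-(4-methoxyphenyl)-4H-chromen-4-one; 11 2-(4-methoxyphenyl)-5-(phenylsulfonyl)-4H-pyran-4-one
Product: 13 6-[5,7-bis(benzyloxy)-2-(4-methoxyphenyl)-4-oxo-4H-chromen-8-yl]-5,7-dihydroxy-2-(4-methoxyphenyl)-4H-chromen-4-one, via angular sulfone adduct 12 (not isolated)
Conditions: 11, TMSOTf (1.2 equiv), CH2Cl2, 20 °C; 6 (1.3 equiv), −78 → 20 °C; solvent exchanged for MeCN, DBU (5 equiv), MeOH (5 equiv), 20 → 60 °C; 1 M HCl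
Reagents that add atoms: none
Why: Proposed new method: TMSOTf O-silylates pyranone 11 to a 4-silyloxypyrylium ion, and the terminal CH2 of diene 6 adds to its C6 in a vinylogous Mukaiyama–Michael reaction, which makes the C8–C8a bond of unit 1. DBU and methanol then release the α-sulfonyl enolate, whose carbon attacks the ester carbonyl in a 6-exo-trig Dieckmann-type closure (C4a–C5 bond, ring A, methanol expelled) to give adduct 12; a concerted (4+2) addition across the same double bond would lead to the same adduct. In the dienol form of 12 the angular sulfone and the C8a hydrogen occupy the two saturated carbons of a cyclohexa-1,3-diene, so base-induced loss of benzenesulfinic acid is an aromatising elimination of the kind by which sulfonylcyclohexadienes give arenes, and tautomerisation delivers the 5,7-diol. The closest known reactions are silyl-triflate-mediated additions of 1,3-bis(silyloxy)butadienes to C2 of chromones and Diels–Alder–aromatisation sequences of chromones that carry a second acceptor on C3; a sulfonylpyranone has not been used in this way. The step needs head-to-tail regiochemistry and closure on the ester instead of aldol closure on the C4 carbonyl: the CH2 terminus is the only unhindered nucleophilic carbon of the diene, C6 is the only unsubstituted pyrylium position and lies β to the sulfone, the aryl-bearing diene carbon could close only to a quaternary centre that cannot aromatise, and O1 stays on C8a (a retro-oxa-Michael opening can only re-close there), so the unit 2 aryl ends on C6 and not on C8. No stereocentre is kept, since the C4a and C8a centres of 12 disappear on aromatisation and the biaryl axis forms as the racemate.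

Step 8
Reactants: 13 6-[5,7-bis(benzyloxy)-2-(4-methoxyphenyl)-4-oxo-4H-chromen-8-yl]-5,7-dihydroxy-2-(4-methoxyphenyl)-4H-chromen-4-one
Product: 14 6-[5,7-dihydroxy-2-(4-methoxyphenyl)-4-oxo-4H-chromen-8-yl]-5,7-dihydroxy-2-(4-methoxyphenyl)-4H-chromen-4-one
Conditions: H2 (1 atm), palladium on carbon (10 % Pd/C), THF–MeOH, 20 °C
Reagents that add atoms: none
Why: Hydrogenolysis of benzyl aryl ethers over palladium on carbon at ambient pressure cleaves only the two benzylic C–O bonds and leaves the methyl ethers, the phenols and both pyranone C2=C3 bonds intact, and no stereocentre is involved.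

Compound list

1 | acacetin, 5,7-dihydroxy-2-(4-methoxyphenyl)-4H-chromen-4-one | COc1ccc(cc1)-c1cc(=O)c2c(O)cc(O)cc2o1 | starting material
2 | 5,7-bis(benzyloxy)-2-(4-methoxyphenyl)-4H-chromen-4-one | COc1ccc(cc1)-c1cc(=O)c2c(OCc3ccccc3)cc(OCc3ccccc3)cc2o1 | intermediate
3 | 5,7-bis(benzyloxy)-8-iodo-2-(4-methoxyphenyl)-4H-chromen-4-one | COc1ccc(cc1)-c1cc(=O)c2c(OCc3ccccc3)cc(OCc3ccccc3)c(I)c2o1 | intermediate
4 | methyl acetoacetate (methyl 3-oxobutanoate) | COC(=O)CC(C)=O | starting material
5 | methyl 2-[5,7-bis(benzyloxy)-2-(4-methoxyphenyl)-4-oxo-4H-chromen-8-yl]-3-oxobutanoate (racemic, enolisable α-carbon) | COC(=O)C(C(C)=O)c1c(OCc2ccccc2)cc(OCc2ccccc2)c2c(=O)cc(oc12)-c1ccc(OC)cc1 | intermediate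
6 | 5,7-bis(benzyloxy)-8-[(1Z)-1-methoxy-1,3-bis(trimethylsilyloxy)buta-1,3-dien-2-yl]-2-(4-methoxyphenyl)-4H-chromen-4-one | C=C(O[Si](C)(C)C)/C(=C(/OC)O[Si](C)(C)C)c1c(OCc2ccccc2)cc(OCc2ccccc2)c2c(=O)cc(oc12)-c1ccc(OC)cc1 | intermediate
7 | 1-(phenylsulfonyl)propan-2-one | CC(=O)CS(=O)(=O)c1ccccc1 | starting material
8 | (3E)-4-(dimethylamino)-3-(phenylsulfonyl)but-3-en-2-one | CC(=O)/C(=C\N(C)C)S(=O)(=O)c1ccccc1 | intermediate
9 | 4-methoxybenzoyl chloride | COc1ccc(cc1)C(Cl)=O | starting material
10 | acylated enaminone (not isolated), (4E)-5-(dimethylamino)-1-(4-methoxyphenyl)-4-(phenylsulfonyl)pent-4-ene-1,3-dione | COc1ccc(cc1)C(=O)CC(=O)/C(=C\N(C)C)S(=O)(=O)c1ccccc1 | intermediate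
11 | 2-(4-methoxyphenyl)-5-(phenylsulfonyl)-4H-pyran-4-one | COc1ccc(cc1)-c1cc(=O)c(co1)S(=O)(=O)c1ccccc1 | intermediate
12 | angular sulfone adduct (not isolated), rac-cis-6-[5,7-bis(benzyloxy)-2-(4-methoxyphenyl)-4-oxo-4H-chromen-8-yl]-7-hydroxy-2-(4-methoxyphenyl)-4a-(phenylsulfonyl)-8,8a-dihydro-4H-chromene-4,5(4aH)-dione; sulfonyl group and 8a-hydrogen on the same face, one enantiomer drawn, written as the neutral enol | COc1ccc(cc1)C1=CC(=O)[C@]2(S(=O)(=O)c3ccccc3)C(=O)C(=C(O)C[C@@H]2O1)c1c(OCc2ccccc2)cc(OCc2ccccc2)c2c(=O)cc(oc12)-c1ccc(OC)cc1 | intermediate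
13 | 6-[5,7-bis(benzyloxy)-2-(4-methoxyphenyl)-4-oxo-4H-chromen-8-yl]-5,7-dihydroxy-2-(4-methoxyphenyl)-4H-chromen-4-one | COc1ccc(cc1)-c1cc(=O)c2c(O)c(-c3c(OCc4ccccc4)cc(OCc4ccccc4)c4c(=O)cc(-c5ccc(OC)cc5)oc34)c(O)cc2o1 | intermediate
14 | 6-[5,7-dihydroxy-2-(4-methoxyphenyl)-4-oxo-4H-chromen-8-yl]-5,7-dihydroxy-2-(4-methoxyphenyl)-4H-chromen-4-one (6,8-linked biapigenin bis(4'-methyl ether)) | COc1ccc(-c2cc(=O)c3c(O)c(-c4c(O)cc(O)c5c(=O)cc(-c6ccc(OC)cc6)oc45)c(O)cc3o2)cc1 | target

Total step count: 8. Longest linear sequence: 6 steps (steps 1, 2, 3, 4, 7, 8); steps 5 and 6 build the pyranone in parallel.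

Steps most likely to fail

1. Step 7 (proposed new method). The hindered diene may lose its silyl groups before it adds. The sequence may stop after the first C–C bond or drain into retro-oxa-Michael opening of the O1–C8a bond. The angular sulfinate, which has no acidified β-hydrogen, may leave too slowly, so that deacylation competes with aromatisation. The fallback uses known cross-coupling chemistry; it sets out from iodide 3 and acacetin 1 and comes back to the route at target 14. Iodide 3 is borylated (B2pin2, PdCl2(dppf), KOAc, dioxane, 90 °C) to 5,7-bis(benzyloxy)-2-(4-methoxyphenyl)-8-(4,4,5,5-tetramethyl-1,3,2-dioxaborolan-2-yl)-4H-chromen-4-one F1. Acacetin 1 is benzylated at O7 only (BnBr 1.1 equiv, K2CO3, acetone, reflux) to 7-(benzyloxy)-5-hydroxy-2-(4-methoxyphenyl)-4H-chromen-4-one F2. This is iodinated ortho to the chelated 5-hydroxyl (benzyltrimethylammonium dichloroiodate, CaCO3, CH2Cl2–MeOH, 20 °C) to 7-(benzyloxy)-5-hydroxy-6-iodo-2-(4-methoxyphenyl)-4H-chromen-4-one F3, which is benzylated at O5 (BnBr, K2CO3, DMF, 80 °C) to 5,7-bis(benzyloxy)-6-iodo-2-(4-methoxyphenyl)-4H-chromen-4-one F4. Suzuki–Miyaura coupling of F1 with F4 (Pd(OAc)2, SPhos, K3PO4, toluene–water, 100 °C) should give the tetra-O-benzyl 6,8-linked biflavone F5, and hydrogenolysis under the conditions of step 8 then gives 14.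

2. Step 3. Coupling at the doubly ortho-substituted C8–I bond may be slow, iodine may be lost reductively, and the product may shed its acetyl group by retro-Claisen cleavage under carbonate. The fallback sets out from iodide 3 and comes back at keto ester 5. Palladium-catalysed coupling of 3 with the Reformatsky reagent BrZnCH2CO2Me (Pd(dba)2, P(t-Bu)3, THF, 20 → 50 °C; zerovalent palladium inserts into the C–I bond and the zinc enolate transmetalates) should give methyl 2-[5,7-bis(benzyloxy)-2-(4-methoxyphenyl)-4-oxo-4H-chromen-8-yl]acetate F6. Claisen C-acetylation of its lithium enolate (LiN(SiMe3)2 2.2 equiv, THF, −78 °C; 1-acetylimidazole) returns 5. Any deacetylated material from step 3 is this same ester and can be fed in here.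

3. Step 4. Silylation may stop at the mono(silyl) enol ether because the γ-methyl group of the hindered keto ester is only weakly acidified, and the ketene acetal may hydrolyse on handling. The fallback sets out from keto ester 5 and comes back at diene 6; it replaces one-pot soft enolisation by kinetic deprotonation of an isolated enol ether. Silylation with TMSCl and Et3N (CH2Cl2, 20 °C) gives methyl (2Z)-2-[5,7-bis(benzyloxy)-2-(4-methoxyphenyl)-4-oxo-4H-chromen-8-yl]-3-(trimethylsilyloxy)but-2-enoate F7. This is deprotonated at the methyl group by LiN(i-Pr)2 in the presence of TMSCl (internal quench, THF, −78 °C), so that the dienolate is trapped as 6 before the base can attack the chromone.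

Further compounds

F1 | step 7 | 5,7-bis(benzyloxy)-2-(4-methoxyphenyl)-8-(4,4,5,5-tetramethyl-1,3,2-dioxaborolan-2-yl)-4H-chromen-4-one | COc1ccc(cc1)-c1cc(=O)c2c(OCc3ccccc3)cc(OCc3ccccc3)c(B3OC(C)(C)C(C)(C)O3)c2o1
F2 | step 7 | 7-(benzyloxy)-5-hydroxy-2-(4-methoxyphenyl)-4H-chromen-4-one | COc1ccc(cc1)-c1cc(=O)c2c(O)cc(OCc3ccccc3)cc2o1
F3 | step 7 | 7-(benzyloxy)-5-hydroxy-6-iodo-2-(4-methoxyphenyl)-4H-chromen-4-one | COc1ccc(cc1)-c1cc(=O)c2c(O)c(I)c(OCc3ccccc3)cc2o1
F4 | step 7 | 5,7-bis(benzyloxy)-6-iodo-2-(4-methoxyphenyl)-4H-chromen-4-one | COc1ccc(cc1)-c1cc(=O)c2c(OCc3ccccc3)c(I)c(OCc3ccccc3)cc2o1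
F5 | step 7 | 5,7-bis(benzyloxy)-6-[5,7-bis(benzyloxy)-2-(4-methoxyphenyl)-4-oxo-4H-chromen-8-yl]-2-(4-methoxyphenyl)-4H-chromen-4-one | COc1ccc(cc1)-c1cc(=O)c2c(OCc3ccccc3)c(-c3c(OCc4ccccc4)cc(OCc4ccccc4)c4c(=O)cc(-c5ccc(OC)cc5)oc34)c(OCc3ccccc3)cc2o1
F6 | step 3 | methyl 2-[5,7-bis(benzyloxy)-2-(4-methoxyphenyl)-4-oxo-4H-chromen-8-yl]acetate | COC(=O)Cc1c(OCc2ccccc2)cc(OCc2ccccc2)c2c(=O)cc(oc12)-c1ccc(OC)cc1
F7 | step 4 | methyl (2Z)-2-[5,7-bis(benzyloxy)-2-(4-methoxyphenyl)-4-oxo-4H-chromen-8-yl]-3-(trimethylsilyloxy)but-2-enoate | C/C(O[Si](C)(C)C)=C(/C(=O)OC)c1c(OCc2ccccc2)cc(OCc2ccccc2)c2c(=O)cc(oc12)-c1ccc(OC)cc1
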